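(The earlier runs and the new flask stem from a simulated flask from invented constants; scatter was added.)

Take a small charge: cedar, at 0.0070 M, keeps far more of its starting material as ring than oak does at 0.052 M, and that difference is the whole question here.

| flask | starting material | remark | time |
|---|---|---|---|
| cedar | 0.0070 M | run made earlier |  |
| oak | 0.052 M | run made earlier |  |
| blue | 0.012 M |  | 6.0 h |
| red | 0.020 M |  | 6.0 h |
| amber | 0.040 M |  | 6.0 h |
| ochre | 0.0060 M |  | 6.0 h |

| run | time / h | ring / % | starting material / % |
|---|---|---|---|
| cedar | 0.417 | 55.7 | 15.3 |
| cedar | 0.833 | 62.3 | 4.5 |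
| cedar | 1.33 | 64.2 | 0.2 |
| cedar | 1.50 | 61.9 | 0 |
| cedar | 2.00 | 59.8 | 0.4 |
| cedar | 2.50 | 57.6 | 0 |
| cedar | 3.00 | 56.8 | 0.2 |
| oak | 0.417 | 23.7 | 4.0 |
| oak | 0.833 | 25.2 | 0.4 |
| oak | 1.33 | 24.1 | 0 |
| oak | 1.50 | 23.4 | 0.6 |
| oak | 2.00 | 21.9 | 0.8 |
| oak | 2.50 | 24.0 | 0 |
| oak | 3.00 | 18.7 | 0 |

(each reading ± 1 percentage point)

- ranking by amount of ring, in percent of the starting material charged, from high to low, at 6.0 h (blue / red / amber / ochre)
- the amount of ring, in percent of the starting material charged of the flask you put first, at 6.0 h
- the amount of ring, in percent of the starting material charged of the flask you put last, at 6.0 h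



First read the ring's loss. Between its peak reading and its last, cedar loses ring at 0.0733 h⁻¹. Run that back from the peak readings and you get a ring share before any loss, its selectivity, of 70.8 % in cedar and 26.8 % in oak.

Now suppose closure goes with the first power of starting material and the competing loss with the second. Then one concentration describes both runs: the even concentration, the concentration of starting material at which closure and the competing loss use it equally fast. The concentration falls during a run, so the share is taken over that whole fall:

share = (even concentration / charge) × ln(one + charge / even concentration)

This has no direct solution, so put in oak's share and repeat. With cedar's charge as the first guess you get 0.00653 M, and a second pass gives 0.00635 M, which I take. Put into cedar's charge, it gives a share of 67.4 %, where the readings gave 70.8 %.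

The shares are then 70.4 % for ochre and 31.6 % for amber. With survival 0.644 at 6.0 h, my reckoning gives 45.3 % for ochre and 20.3 % for amber.

Turn the question round. For amber to beat ochre, ochre's ring has to be lost faster than amber's by 0.134 h⁻¹, twice cedar's entire loss. Yet oak reads 0.138 h⁻¹, leaning on its last point, which is faster than cedar, not slower.

The forecast, reading “first-order ring closure competing with second-order oligomerisation”, says ochre > blue > red > amber, with 46 % and 21 %; mine stands slightly lower for ochre and for amber.

The flask gives ochre > blue > red > amber, with 43.6 % and 18.5 %.

    starting material + open dimer → open trimer (k = 165 L mol⁻¹ h⁻¹)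
    ring → over-reaction product (k = 0.0943 h⁻¹)
    starting material + ring → side product (k = 0.671 L mol⁻¹ h⁻¹)
    starting material → ring (k = 3.07 h⁻¹)
    2 starting material → open dimer (k = 174 L mol⁻¹ h⁻¹)

In ochre, starting material has a half-life of 0.23 h by closure, while ring has one of 7.4 h by passing into over-reaction product, 32.6 times longer. Nearly all of ochre's closure is done by 1.20 h, whereas its ring loss has 54 % of its turnover behind it by 3.00 h. The even concentration of 0.00635 M gave 45.3 % for ochre, which stands at 43.6 %. For the neighbour charged with 0.024 M it gives 26.7 %, and that flask stands at 25.2 %.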